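Read at 12 min: the flasks below differ from the epsilon run in two settings, time and free catalyst.

in all of them: starting material 11 mM; coupling partner 27.5 mM
- epsilon: free catalyst 12 µM; run made earlier
- autumn: free catalyst 20 µM; time 12 min
- midnight: free catalyst 11 µM; time 12 min
- dusk: free catalyst 8.0 µM; time 12 min
- dawn: free catalyst 6.0 µM; time 12 min
- winter: free catalyst 15 µM; time 12 min

- epsilon (time / min: product / %, starting material / %): 0.833: 3.5, 96.6; 2.00: 6.8, 94.4; 4.00: 9.5, 88.6; 6.00: 15.3, 86.7; 8.00: 17.7, 81.6

(each reading ± 1 percentage point)

- the earlier runs were read with a standard deviation of 1 percentage point
- no earlier run changes the charge of free catalyst; that part of a forecast is a guess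

* the flasks put in order of amount of product, in percent of the starting material charged, best first, at 12 min (autumn / midnight / dusk / dawn / winter)
* the amount of product, in percent of the starting material charged of the flask you put first, at 12 min
* the amount of product, in percent of the starting material charged of the flask you put last, at 12 min

Take the last epsilon reading and define the apparent rate constant k as minus the natural logarithm of the fraction of the charged starting material that is not product, divided by the time: 0.0243 min⁻¹, a reading that carries the scatter. Turn the time first. At 12 µM, k carries the 17.7% read at 8.00 min to 25.3% at 12 min. Now turn the catalyst, which no earlier run has varied. Assume that k scales with the charge; this is my guess, not a reading. At 8.00 min, a charge of 20 µM then gives 27.7%. Turn both, and my reckoning puts autumn at 38.6% and dawn at 13.6%, with the flasks ranked by charge.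

The forecast gives autumn > winter > midnight > dusk > dawn, with 36% for autumn (29% to 43%) and 14.5% for dawn (11% to 19%). Its ranking “rests on the assumption that rate rises monotonically with catalyst”. Its autumn figure is lower than mine, and its dawn figure higher.

    coupling partner + free catalyst ⇌ catalyst intermediate A (K = 18.0 L mol⁻¹, k = 567 L mol⁻¹ s⁻¹)
    starting material + catalyst intermediate A → catalyst intermediate B (k = 301 L mol⁻¹ s⁻¹)
    catalyst intermediate B → free catalyst + product (k = 0.914 s⁻¹)
    catalyst intermediate B → spent catalyst (k = 0.00256 s⁻¹)

The flasks came out as autumn > winter > midnight > dusk > dawn, with autumn at 36.7% and dawn at 11.8%, both inside the forecast's ranges. My autumn figure from k lies 1.9 percentage points high, and winter, reckoned the same way, gives 30.6% against its 28.3%. In dawn at 12.0 min, catalyst intermediate B made free catalyst and product 360 times as fast as it went to spent catalyst, yet spent catalyst already stood at 60.6% of the catalyst charged, against 56.5% in autumn. Left until 120 min, dawn holds 19.5% of product.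

The readings were computed on assumed constants, noise included.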